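**Retrosynthetic overview**
- **Feature:** ring A bears OMe at C6 and C7 and H at C5 and C8. Its C4a–C8a edge is shared with pyranone ring B (C4a holds the C4 carbonyl, C8a holds O1). This edge maps onto the triple bond of 4,5-dimethoxybenzyne, whose two aryne carbons are equivalent, so no regiochemical question arises.
- Target 20 ⇒ benzyl ether 19. The ring C phenol must be masked because an aryne would arylate it.
- 19 ⇒ aryne precursor 6 + 5-arylpent-2-ynoic acid 16, cutting O1–C8a, C4–C4a and O1–C2 in one operation. Ring B is the only ring made; rings A and C are bought.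
- 6 ⇒ 3,4-dimethoxyphenol 1 (bromination, O-silylation, retro-Brook shift and triflation).
- 16 ⇒ O-benzylvanillin 7 by way of benzylic bromide 9 and lithiated 1-(trimethylsilyl)propyne, then desilylation and carboxylation. A propargyl metal added to aldehyde 7 would leave a benzylic carbinol instead of the CH2–CH2 link, so the halide is used.

Key step: step 9

Remark: the target has no stereocentre and no configured double bond, so the SMILES strings carry no stereo descriptors and no step needs stereocontrol.

Step 1
Reactants: 1 3,4-dimethoxyphenol
Product: 2 2-bromo-4,5-dimethoxyphenol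
Conditions: NBS (1.0 equiv), MeCN, 0 °C
Reagents that add atoms: N-bromosuccinimide, O=C1CCC(=O)N1Br
Why: Electrophilic aromatic bromination should go to C6 of 1, ortho to the hydroxyl and para to the 3-methoxy group, because C2 is crowded between two oxygen substituents and C5 is not activated by the hydroxyl.

Step 2
Reactants: 2 2-bromo-4,5-dimethoxyphenol
Product: 3 (2-bromo-4,5-dimethoxyphenoxy)trimethylsilane
Conditions: HMDS, THF, reflux; evaporation, used crude
Reagents that add atoms: hexamethyldisilazane, C[Si](C)(C)N[Si](C)(C)C
Why: O-silylation of a phenol with HMDS forms only a volatile co-product, so the moisture-sensitive silyl ether can be carried on without purification.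

Step 3
Reactants: 3 (2-bromo-4,5-dimethoxyphenoxy)trimethylsilane
Product: 6 4,5-dimethoxy-2-(trimethylsilyl)phenyl trifluoromethanesulfonate, via aryllithium 4 (not isolated), via lithium phenoxide 5 (not isolated)
Conditions: n-BuLi (1.1 equiv), THF, −78 °C; then Tf2O (1.2 equiv), −78 °C to rt
Reagents that add atoms: trifluoromethanesulfonic anhydride, O=S(=O)(OS(=O)(=O)C(F)(F)F)C(F)(F)F
Why: Bromine–lithium exchange, faster than any ortho-lithiation at −78 °C, gives 4, whose silyl group moves from oxygen to the carbanion (retro-Brook 1,3-shift) to give phenoxide 5, and O-triflation of 5 completes the standard sequence to o-silylaryl triflates.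

Step 4
Reactants: 7 O-benzylvanillin (4-(benzyloxy)-3-methoxybenzaldehyde)
Product: 8 [4-(benzyloxy)-3-methoxyphenyl]methanol
Conditions: NaBH4, MeOH–THF, 0 °C
Reagents that add atoms: none
Why: Borohydride reduction of an aromatic aldehyde is selective and leaves the aryl methyl and aryl benzyl ethers untouched.

Step 5
Reactants: 8 [4-(benzyloxy)-3-methoxyphenyl]methanol
Product: 9 1-(benzyloxy)-4-(bromomethyl)-2-methoxybenzene
Conditions: PBr3 (0.4 equiv), CH2Cl2, 0 °C; aqueous wash, used without chromatography
Reagents that add atoms: phosphorus tribromide, BrP(Br)Br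
Why: Bromination of a benzylic alcohol with PBr3 (phosphite ester formation, then displacement by bromide) is fast at 0 °C for this electron-rich system, and immediate use avoids self-alkylation of the labile bromide.

Step 6
Reactants: 9 1-(benzyloxy)-4-(bromomethyl)-2-methoxybenzene; 10 1-(trimethylsilyl)propyne
Product: 12 {4-[4-(benzyloxy)-3-methoxyphenyl]but-1-yn-1-yl}trimethylsilane, via lithiated silylpropyne 11 (not isolated)
Conditions: 10 (1.3 equiv), n-BuLi (1.2 equiv), THF, −78 °C; then 9, −78 °C to rt
Reagents that add atoms: none
Why: Propargylic lithiation of a silyl-capped propyne followed by SN2 alkylation with a benzylic bromide is a standard three-carbon homologation in which the silyl group blocks the acetylenic end and favours bond formation at the propargylic carbon, giving the CH2–CH2 link directly.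

Step 7
Reactants: 12 {4-[4-(benzyloxy)-3-methoxyphenyl]but-1-yn-1-yl}trimethylsilane
Product: 13 1-(benzyloxy)-4-(but-3-yn-1-yl)-2-methoxybenzene
Conditions: K2CO3, MeOH–THF, rt
Reagents that add atoms: none
Why: Carbonate-promoted methanolysis of the C(sp)–Si bond (protiodesilylation) is mild and touches no other group in the molecule.

Step 8
Reactants: 13 1-(benzyloxy)-4-(but-3-yn-1-yl)-2-methoxybenzene
Product: 16 5-[4-(benzyloxy)-3-methoxyphenyl]pent-2-ynoic acid, via lithium acetylide 14 (not isolated), via lithium alkynoate 15 (not isolated)
Conditions: n-BuLi (1.05 equiv), THF, −78 °C; dry CO2, −78 to 0 °C; 1 M HCl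
Reagents that add atoms: carbon dioxide, O=C=O
Why: The acetylenic hydrogen is by far the most acidic site, so deprotonation and carboxylation of the lithium acetylide with CO2 should give the alk-2-ynoic acid without touching the benzyl ether at −78 °C.

Step 9
Reactants: 6 4,5-dimethoxy-2-(trimethylsilyl)phenyl trifluoromethanesulfonate; 16 5-[4-(benzyloxy)-3-methoxyphenyl]pent-2-ynoic acid
Product: 19 2-{2-[4-(benzyloxy)-3-methoxyphenyl]ethyl}-6,7-dimethoxy-4H-chromen-4-one, via 4,5-dimethoxybenzyne 17 (not isolated), via hydroxyaryl ynone 18 (not isolated)
Conditions: 6 (1.5 equiv), 16 (1.0 equiv), dried CsF (4 equiv), THF (0.02 M), 125 °C, sealed tube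
Reagents that add atoms: none
Why: Desilylation of 6 by fluoride with loss of triflate sets free aryne 17, the carboxylate oxygen of 16 binds one aryne carbon (O1–C8a), the carbanion on the adjacent carbon is acylated by the new ester (C4a–C4, an anionic Fries-type shift by way of a strained four-ring alkoxide) to give the phenoxide of ynone 18, and this phenoxide adds to the alkyne β-carbon (O1–C2) while the proton brought in by the acid ends up on C3. The closest known reaction type is the CsF-mediated insertion of arynes into the C–O bond of carboxylic acids in hot THF, which gives o-hydroxyaryl ketones and with conjugated acids runs on to the oxygen heterocycle in the same flask; base-induced closure of o-hydroxyaryl ynones to chromones is also known on its own. Ring B, the only ring closed, forms by a 6-endo-dig oxa-Michael addition, and no stereocentre is created. No regiocontrol is needed, since the mirror plane of 17 makes its two aryne carbons equivalent and either sense of addition places the methoxy groups at C6 and C7. The step needs the acyl shift to be faster than proton capture by the carbanion (which would stop at the aryl ester), and high temperature, high dilution, dried CsF and the slow aryne release by the poorly soluble fluoride all work in that direction. Closure at the β-carbon instead of 5-exo at the α-carbon follows from the polarisation of the ynone, an allenyl ketone tautomer would be attacked at its central carbon and lead to the same chromone, and the benzyl ether keeps the ring C oxygen from being arylated.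

Step 10
Reactants: 19 2-{2-[4-(benzyloxy)-3-methoxyphenyl]ethyl}-6,7-dimethoxy-4H-chromen-4-one
Product: 20 2-[2-(4-hydroxy-3-methoxyphenyl)ethyl]-6,7-dimethoxy-4H-chromen-4-one
Conditions: H2 (1 atm), 10% Pd/C, EtOAc–MeOH, rt, stopped when 19 is consumed
Reagents that add atoms: none
Why: Hydrogenolysis of an aryl benzyl ether on Pd/C at atmospheric pressure should be much faster than hydrogenation of the C2=C3 bond, which is a deactivated vinylogous ester inside the conjugated pyranone.

**Compound list**
1 | 3,4-dimethoxyphenol | COc1ccc(O)cc1OC | starting material
2 | 2-bromo-4,5-dimethoxyphenol | COc1cc(O)c(Br)cc1OC | intermediate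
3 | (2-bromo-4,5-dimethoxyphenoxy)trimethylsilane | COc1cc(O[Si](C)(C)C)c(Br)cc1OC | intermediate
4 | {4,5-dimethoxy-2-[(trimethylsilyl)oxy]phenyl}lithium (formed in the flask) | COc1cc(O[Si](C)(C)C)c([Li])cc1OC | intermediate
5 | lithium 4,5-dimethoxy-2-(trimethylsilyl)phenoxide (formed in the flask) | COc1cc([O-])c([Si](C)(C)C)cc1OC.[Li+] | intermediate
6 | 4,5-dimethoxy-2-(trimethylsilyl)phenyl trifluoromethanesulfonate | COc1cc([Si](C)(C)C)c(OS(=O)(=O)C(F)(F)F)cc1OC | intermediate
7 | O-benzylvanillin, 4-(benzyloxy)-3-methoxybenzaldehyde | COc1cc(C=O)ccc1OCc1ccccc1 | starting material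
8 | [4-(benzyloxy)-3-methoxyphenyl]methanol | COc1cc(CO)ccc1OCc1ccccc1 | intermediate
9 | 1-(benzyloxy)-4-(bromomethyl)-2-methoxybenzene | COc1cc(CBr)ccc1OCc1ccccc1 | intermediate
10 | 1-(trimethylsilyl)propyne | CC#C[Si](C)(C)C | starting material
11 | [3-(trimethylsilyl)prop-2-yn-1-yl]lithium (formed in the flask) | [Li]CC#C[Si](C)(C)C | intermediate
12 | {4-[4-(benzyloxy)-3-methoxyphenyl]but-1-yn-1-yl}trimethylsilane | COc1cc(CCC#C[Si](C)(C)C)ccc1OCc1ccccc1 | intermediate
13 | 1-(benzyloxy)-4-(but-3-yn-1-yl)-2-methoxybenzene | COc1cc(CCC#C)ccc1OCc1ccccc1 | intermediate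
14 | {4-[4-(benzyloxy)-3-methoxyphenyl]but-1-yn-1-yl}lithium (formed in the flask) | COc1cc(CCC#C[Li])ccc1OCc1ccccc1 | intermediate
15 | lithium 5-[4-(benzyloxy)-3-methoxyphenyl]pent-2-ynoate (formed in the flask) | COc1cc(CCC#CC(=O)[O-])ccc1OCc1ccccc1.[Li+] | intermediate
16 | 5-[4-(benzyloxy)-3-methoxyphenyl]pent-2-ynoic acid | COc1cc(CCC#CC(=O)O)ccc1OCc1ccccc1 | intermediate
17 | 4,5-dimethoxybenzyne (formed in the flask) | COC1=CC#CC=C1OC | intermediate
18 | 5-[4-(benzyloxy)-3-methoxyphenyl]-1-(2-hydroxy-4,5-dimethoxyphenyl)pent-2-yn-1-one (formed in the flask, present as its phenoxide) | COc1cc(CCC#CC(=O)c2cc(OC)c(OC)cc2O)ccc1OCc1ccccc1 | intermediate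
19 | 2-{2-[4-(benzyloxy)-3-methoxyphenyl]ethyl}-6,7-dimethoxy-4H-chromen-4-one | COc1cc(CCc2cc(=O)c3cc(OC)c(OC)cc3o2)ccc1OCc1ccccc1 | intermediate
20 | 2-[2-(4-hydroxy-3-methoxyphenyl)ethyl]-6,7-dimethoxy-4H-chromen-4-one | COc1cc(CCc2cc(=O)c3cc(OC)c(OC)cc3o2)ccc1O | target

**Total step count:** 10
**Longest linear sequence:** 7 (steps 4 to 10)

**Steps most likely to fail**

1. **Step 9.**
   - What may go wrong:
     - The carbanion may pick up a proton before the acyl shift, so the sequence ends at simple O-arylation.
     - The alkynoate may lose CO2 at 125 °C.
     - The phenoxide may be arylated by a second aryne before it closes.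
     - Part of the closure may go 5-exo. An aliphatic alk-2-ynoic acid with propargylic hydrogens is also a more base-sensitive member of the acid class than those usually used.
   - Fallback, setting out from 1 and 13 and coming back at 19: 1 is iodinated with N-iodosuccinimide in MeCN at 0 °C, at the same position as in step 1, to give 2-iodo-4,5-dimethoxyphenol F1. F1 is then joined with alkyne 13 and carbon monoxide in a carbonylative Sonogashira annulation (PdCl2(dppf) catalyst, Et2NH, CO, 120 °C, autoclave). This is a known entry to 2-substituted chromones. It passes through ynone 18 and, in a secondary amine medium, closes 6-endo to 19.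

2. **Step 6.**
   - What may go wrong:
     - The lithium reagent may react in part through its allenyl terminus.
     - Halogen–metal exchange may lead to homocoupling of the very reactive benzylic bromide.
     - The bromide may decay by self-alkylation before it is used.
   - Fallback, setting out from 7 and coming back at 13 (it replaces steps 4 to 7): Barbier propargylation of aldehyde 7 with propargyl bromide and zinc dust in THF and aqueous NH4Cl gives 1-[4-(benzyloxy)-3-methoxyphenyl]but-3-yn-1-ol F2 (racemic). Its benzylic hydroxyl ionises readily thanks to the para benzyloxy group. It is removed by ionic hydrogenation (Et3SiH, CF3CO2H, CH2Cl2, 0 °C) to give 13.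

3. **Step 10.**
   - What may go wrong: saturation of the C2=C3 bond may set in before the benzyl ether is fully cleaved, or the hydrogenolysis may stall.
   - Fallback, setting out from 19 and coming back at 20: a non-reductive Lewis acid debenzylation with BCl3 and pentamethylbenzene as cation scavenger in CH2Cl2 at −78 °C. This cannot touch the pyranone double bond. It should spare the aryl methyl ethers, none of which sits peri to the carbonyl. It makes no new compound (F0).

**Further compounds**
F1 | step 9 | 2-iodo-4,5-dimethoxyphenol | COc1cc(O)c(I)cc1OC
F2 | step 6 | 1-[4-(benzyloxy)-3-methoxyphenyl]but-3-yn-1-ol (racemic) | COc1cc(C(O)CC#C)ccc1OCc1ccccc1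
F0 | step 10 | none | none
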